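**Plan**
- Numbering: bicyclo[3.3.1]nonane core; C1 = prenyl bridgehead beside C8 (CMe2); C2–C3–C4 = the acylated, enolised 1,3-dione of ring A; C5 = geranyl bridgehead; C6–C7–C8 lie in ring B; C9 = bridging ketone.
- Retrosynthetic cuts, in order: C3–aroyl; C5–geranyl; the C7–CH2 side-chain bond (back to a 7-methylene, hence a 7-ketone and a 7-carbinol); C5–C6 (a 1,2-shift, C6 having sat on C9); then C1–C2 and C5–C9 together.
- Enabling feature: C2, C3, C4 and C5 of ring A are the four carbons of diketene, and C9 with C1, C8, C7, C6 is a cyclopentanone whose enolate carbon is C1. Acylation at C1 and aldol addition at C9 therefore build the dione ring in one operation.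
- Forward order: cyclopentenone (allethrolone) → C8 gem-dimethyl and C1 enolate by conjugate methylation → six-membered dione ring by diketene annulation (cis-hydrindane) → ring expansion to the bicyclo[3.3.1]nonane (rings A and B) → C7 side chain → C5 geranyl → C3 aroyl → unmasking.
- Stereochemistry: the (R)-carbinol of allethrolone (future C7) sends diketene to the opposite face and so fixes C1, C9 and, through the shift, C5. The carbinol is then erased and C7 is set anew by exo-face hydroboration of the 7-methylene, which leaves the prenyl group endo (cis to the C2–C4 bridge of ring A).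

Key step: step 4

Assumption: (R)-allethrolone is bought as the single enantiomer (both antipodes arise in pyrethroid manufacture; lipase hydrolysis of the racemic acetate also supplies it).

Step 1
Reactants: 1 (R)-allethrolone
Product: 2 (4R)-4-(tert-butyldimethylsilyloxy)-3-methyl-2-(prop-2-enyl)cyclopent-2-en-1-one
Conditions: TBSCl, imidazole, DMF, 0 °C → rt
Reagents that add atoms: tert-butyldimethylsilyl chloride, CC(C)(C)[Si](C)(C)Cl
Why: Silyl ether formation at the secondary allylic alcohol leaves the carbinol centre untouched and installs the bulky group that steers step 4.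

Step 2
Reactants: 2; 3 2-methylbut-2-ene
Product: 4 (4R)-4-(tert-butyldimethylsilyloxy)-3-methyl-2-(3-methylbut-2-enyl)cyclopent-2-en-1-one
Conditions: second-generation Grubbs catalyst RuCl2(=CHPh)(PCy3)(SIMes) (5 mol %), 2-methylbut-2-ene (excess), CH2Cl2, 40 °C
Reagents that add atoms: 2-methylbut-2-ene, CC=C(C)C
Why: Olefin cross-metathesis of the terminal allyl group with the trisubstituted alkene should give the prenyl group, the tetrasubstituted enone double bond being inert to the catalyst.

Step 3
Reactants: 4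
Product: 5 tert-butyl-[(1R)-2,2-dimethyl-3-(3-methylbut-2-enyl)-4-(trimethylsilyloxy)cyclopent-3-en-1-yl]oxy-dimethylsilane
Conditions: MeMgBr, CuBr·SMe2 (cat.), TMSCl, HMPA, THF, −78 → −30 °C
Reagents that add atoms: methylmagnesium bromide, C[Mg]Br; chlorotrimethylsilane, C[Si](C)(C)Cl
Why: Copper-catalysed, silyl chloride-accelerated conjugate addition to the β,β-disubstituted enone creates the gem-dimethyl carbon (no new stereocentre) and traps the regio-defined tetrasubstituted enolate as its silyl enol ether.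

Step 4
Reactants: 5; 6 diketene
Product: 9 cis-fused ketol (2R,3aS,7aR)-2-(tert-butyldimethylsilyloxy)-7a-hydroxy-3,3-dimethyl-3a-(3-methylbut-2-enyl)hexahydro-1H-indene-4,6-dione, via lithium enolate 7 (not isolated), via lithium acetoacetyl-ketone enolate 8 (not isolated)
Conditions: MeLi, THF, 0 °C; then diketene, −78 → −40 °C; AcOH quench
Reagents that add atoms: diketene, C=C1CC(=O)O1
Why: The lithium enolate 7, regio-defined by the silyl enol ether, attacks the acyl carbon of diketene through C1 (C1–C2 bond) and the β-lactone opens to the terminal enolate 8 of the new acetoacetyl ketone, whose CH2 carbon (C5) then adds to the cyclopentanone carbonyl (C5–C9 bond, intramolecular aldol); proton transfer to the β-diketonate makes the cascade irreversible. The closest known reaction type is the acylation–aldol annulation of ketone lithium enolates with diketene. The one ring formed, the six-membered dione ring C1–C2–C3–C4–C5–C9, closes by a 6-(enolexo)-exo-trig aldol addition. C1 is set by approach of diketene anti to the C7 silyloxy group, which together with the C8 methyl group that it pushes pseudoaxial shields its own face; C9 is then set by the tether, since the short chain can reach the carbonyl only from the face it sits on (cis ring fusion). The step needs C- over O-acylation (lithium counter-ion in THF at low temperature), reaction at C1 and not C6 (no enolate equilibration without a proton source) and aldol through C5 and not C3 (attack by C3 would give a four-membered ring).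

Step 5
Reactants: 9
Product: 11 (1R,5S,7R)-7-(tert-butyldimethylsilyloxy)-4-methoxy-8,8-dimethyl-1-(3-methylbut-2-enyl)bicyclo[3.3.1]non-3-ene-2,9-dione (silyloxy group exo), via C5-iodanyl diketone 10 (not isolated)
Conditions: PhI(OAc)2, KOH, MeOH, 0 °C → rt
Reagents that add atoms: methanol, CO
Why: Oxidative ring expansion by a semipinacol 1,2-shift: the extended enolate of the 1,3-diketone is iodanylated at C5 by trivalent iodine, methoxide adds to the neighbouring C4 carbonyl, and the C9 alkoxide pushes C6 from C9 to C5 as iodobenzene leaves, the C4 hemiketal then losing hydroxide to give the vinylogous methyl ester; C6 should migrate because C1 carries an acyl group and migrates poorly, and C5 can only form cis-bridged, so C1 and C7 are untouched.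

Step 6
Reactants: 11
Product: 12 (1R,5S,7R)-7-hydroxy-4-methoxy-8,8-dimethyl-1-(3-methylbut-2-enyl)bicyclo[3.3.1]non-3-ene-2,9-dione
Conditions: TBAF, AcOH, THF, rt → 45 °C
Reagents that add atoms: none
Why: Fluoride-mediated desilylation, buffered so that the vinylogous ester and the bridgehead C–H are not disturbed.

Step 7
Reactants: 12
Product: 13 (1R,5S)-4-methoxy-8,8-dimethyl-1-(3-methylbut-2-enyl)bicyclo[3.3.1]non-3-ene-2,7,9-trione
Conditions: Dess–Martin periodinane, CH2Cl2, 0 °C → rt
Reagents that add atoms: none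
Why: Dess–Martin oxidation of the secondary alcohol removes the relay stereocentre once it has fixed C1 and C5; alkenes and the enol ether are inert.

Step 8
Reactants: 13
Product: 14 (1R,5S)-4-methoxy-8,8-dimethyl-7-methylidene-1-(3-methylbut-2-enyl)bicyclo[3.3.1]non-3-ene-2,9-dione
Conditions: Ph3PCH3Br, KOtBu, THF, 0 °C → rt
Reagents that add atoms: methyltriphenylphosphonium bromide, C[P+](c1ccccc1)(c1ccccc1)c1ccccc1.[Br-]
Why: Wittig methylenation should pick the C7 ketone, because C9 is shielded by both bridgeheads and C2 is a deactivated vinylogous ester carbonyl next to a quaternary carbon.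

Step 9
Reactants: 14; 15 1-bromo-2-methylprop-1-ene
Product: 17 (1R,5S,7S)-4-methoxy-8,8-dimethyl-1,7-bis(3-methylbut-2-enyl)bicyclo[3.3.1]non-3-ene-2,9-dione (C7 side chain endo), via B-alkyl-9-BBN 16 (not isolated)
Conditions: 9-BBN, THF, 0 °C → rt; then 15, PdCl2(dppf) (5 mol %), aq. K3PO4, DMF, 50 °C
Reagents that add atoms: 1-bromo-2-methylprop-1-ene, CC(C)=CBr
Why: Syn, anti-Markovnikov hydroboration of the 1,1-disubstituted alkene by 9-BBN (much slower on the trisubstituted prenyl alkene and on the hindered C9 and vinylogous C2 carbonyls) puts hydrogen on C7 from the exo face, the endo face being closed by ring A (C2–C3–C4), so that the CH2B group, and after B-alkyl Suzuki–Miyaura coupling with the alkenyl bromide the prenyl group, sits endo (7S).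

Step 10
Reactants: 17; 18 geranyl bromide
Product: 20 (1R,5S,7S)-5-[(2E)-3,7-dimethylocta-2,6-dienyl]-4-methoxy-8,8-dimethyl-1,7-bis(3-methylbut-2-enyl)bicyclo[3.3.1]non-3-ene-2,9-dione, via C5 bridgehead organolithium 19 (not isolated)
Conditions: LiN(iPr)2 (LDA), THF, −78 °C; then geranyl bromide, −78 °C → rt
Reagents that add atoms: geranyl bromide, CC(C)=CCC/C(C)=C/CBr
Why: Bridgehead lithiation–alkylation, known for enol ethers of bicyclo[3.3.1]nonane-2,4,9-triones: C5–H, flanked by the C9 ketone and the enol ether carbon, gives a pyramidal carbanion that cannot invert and is alkylated by the allylic bromide with retention.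

Step 11
Reactants: 21 3-acetoxybenzoic acid
Product: 22 3-acetoxybenzoyl chloride
Conditions: (COCl)2, DMF (cat.), CH2Cl2, 0 °C → rt
Reagents that add atoms: oxalyl chloride, O=C(Cl)C(=O)Cl
Why: Acid chloride formation through the chloroiminium (Vilsmeier-type) activation; the aryl acetate is untouched.

Step 12
Reactants: 20; 22
Product: 24 3-{[(1S,5S,7S)-5-[(2E)-3,7-dimethylocta-2,6-dienyl]-4-methoxy-8,8-dimethyl-1,7-bis(3-methylbut-2-enyl)-2,9-dioxobicyclo[3.3.1]non-3-en-3-yl]carbonyl}phenyl acetate, via C3 vinyllithium 23 (not isolated)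
Conditions: lithium 2,2,6,6-tetramethylpiperidide (LiTMP), THF, −78 °C; then 22, −78 → 0 °C
Reagents that add atoms: 3-acetoxybenzoyl chloride, CC(=O)Oc1cccc(c1)C(=O)Cl
Why: α-Lithiation of the vinylogous ester at C3, the only acidic C–H left once both bridgeheads are quaternary, followed by C-acylation with the acid chloride, which is far more electrophilic than the aryl acetate (any acyl scrambling at the phenol is undone in step 13).

Step 13
Reactants: 24
Product: 25 target, (1S,5S,7S)-5-[(2E)-3,7-dimethylocta-2,6-dienyl]-4-hydroxy-3-(3-hydroxybenzoyl)-8,8-dimethyl-1,7-bis(3-methylbut-2-enyl)bicyclo[3.3.1]non-3-ene-2,9-dione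
Conditions: LiOH, dioxane/H2O, 90 °C; then aq. HCl
Reagents that add atoms: lithium hydroxide, [Li+].[OH-]
Why: Addition–elimination hydrolysis of the vinylogous methyl ester and saponification of the aryl acetate in one pot; C1 and C5 are quaternary and C7 is not next to a carbonyl, so no stereocentre can epimerise.

**Compound list**
1 | (R)-allethrolone, (4R)-4-hydroxy-3-methyl-2-(prop-2-enyl)cyclopent-2-en-1-one | O=C1C[C@@H](O)C(C)=C1CC=C | starting material
2 | (4R)-4-(tert-butyldimethylsilyloxy)-3-methyl-2-(prop-2-enyl)cyclopent-2-en-1-one | O=C1C[C@@H](O[Si](C)(C)C(C)(C)C)C(C)=C1CC=C | intermediate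
3 | 2-methylbut-2-ene | CC=C(C)C | starting material
4 | (4R)-4-(tert-butyldimethylsilyloxy)-3-methyl-2-(3-methylbut-2-enyl)cyclopent-2-en-1-one | O=C1C[C@@H](O[Si](C)(C)C(C)(C)C)C(C)=C1CC=C(C)C | intermediate
5 | tert-butyl-[(1R)-2,2-dimethyl-3-(3-methylbut-2-enyl)-4-(trimethylsilyloxy)cyclopent-3-en-1-yl]oxy-dimethylsilane | C[Si](C)(C)OC1=C(CC=C(C)C)C(C)(C)[C@H](O[Si](C)(C)C(C)(C)C)C1 | intermediate
6 | diketene, 4-methylideneoxetan-2-one | C=C1CC(=O)O1 | starting material
7 | lithium (4R)-4-(tert-butyldimethylsilyloxy)-3,3-dimethyl-2-(3-methylbut-2-enyl)cyclopent-1-en-1-olate | [Li]OC1=C(CC=C(C)C)C(C)(C)[C@H](O[Si](C)(C)C(C)(C)C)C1 | intermediate (not isolated)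
8 | lithium 4-[(1S,4R)-4-(tert-butyldimethylsilyloxy)-5,5-dimethyl-1-(3-methylbut-2-enyl)-2-oxocyclopentyl]-4-oxobut-1-en-2-olate (acyl group trans to the silyloxy group) | [Li]OC(=C)CC(=O)[C@@]1(CC=C(C)C)C(C)(C)[C@H](O[Si](C)(C)C(C)(C)C)CC1=O | intermediate (not isolated)
9 | (2R,3aS,7aR)-2-(tert-butyldimethylsilyloxy)-7a-hydroxy-3,3-dimethyl-3a-(3-methylbut-2-enyl)hexahydro-1H-indene-4,6-dione (cis-fused; 3a-prenyl, 7a-hydroxyl and 2-silyloxy on one face) | O[C@]12CC(=O)CC(=O)[C@@]1(CC=C(C)C)C(C)(C)[C@H](O[Si](C)(C)C(C)(C)C)C2 | intermediate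
10 | ketol 9 carrying a methoxy(phenyl)-λ3-iodanyl group on C7 of the indene numbering (C5 of the target; configuration there not defined) | O[C@]12C(I(OC)c3ccccc3)C(=O)CC(=O)[C@@]1(CC=C(C)C)C(C)(C)[C@H](O[Si](C)(C)C(C)(C)C)C2 | intermediate (not isolated)
11 | (1R,5S,7R)-7-(tert-butyldimethylsilyloxy)-4-methoxy-8,8-dimethyl-1-(3-methylbut-2-enyl)bicyclo[3.3.1]non-3-ene-2,9-dione (silyloxy exo, trans to the C2–C4 bridge) | [C@H]12C[C@@H](O[Si](C)(C)C(C)(C)C)C(C)(C)[C@](CC=C(C)C)(C(=O)C=C1OC)C2=O | intermediate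
12 | (1R,5S,7R)-7-hydroxy-4-methoxy-8,8-dimethyl-1-(3-methylbut-2-enyl)bicyclo[3.3.1]non-3-ene-2,9-dione | [C@H]12C[C@@H](O)C(C)(C)[C@](CC=C(C)C)(C(=O)C=C1OC)C2=O | intermediate
13 | (1R,5S)-4-methoxy-8,8-dimethyl-1-(3-methylbut-2-enyl)bicyclo[3.3.1]non-3-ene-2,7,9-trione | [C@H]12CC(=O)C(C)(C)[C@](CC=C(C)C)(C(=O)C=C1OC)C2=O | intermediate
14 | (1R,5S)-4-methoxy-8,8-dimethyl-7-methylidene-1-(3-methylbut-2-enyl)bicyclo[3.3.1]non-3-ene-2,9-dione | [C@H]12CC(=C)C(C)(C)[C@](CC=C(C)C)(C(=O)C=C1OC)C2=O | intermediate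
15 | 1-bromo-2-methylprop-1-ene | CC(C)=CBr | starting material
16 | 9-{[(1R,3S,5S)-6-methoxy-2,2-dimethyl-1-(3-methylbut-2-enyl)-8,9-dioxobicyclo[3.3.1]non-6-en-3-yl]methyl}-9-borabicyclo[3.3.1]nonane, i.e. 14 hydroborated at the methylidene group (CH2B endo, 7S in the core numbering) | [C@H]12C[C@H](CB3C4CCCC3CCC4)C(C)(C)[C@](CC=C(C)C)(C(=O)C=C1OC)C2=O | intermediate (not isolated)
17 | (1R,5S,7S)-4-methoxy-8,8-dimethyl-1,7-bis(3-methylbut-2-enyl)bicyclo[3.3.1]non-3-ene-2,9-dione (C7 prenyl endo, cis to the C2–C4 bridge) | [C@H]12C[C@H](CC=C(C)C)C(C)(C)[C@](CC=C(C)C)(C(=O)C=C1OC)C2=O | intermediate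
18 | geranyl bromide, (2E)-1-bromo-3,7-dimethylocta-2,6-diene | CC(C)=CCC/C(C)=C/CBr | starting material
19 | C5 bridgehead lithio derivative of 17 | [Li][C@]12C[C@H](CC=C(C)C)C(C)(C)[C@](CC=C(C)C)(C(=O)C=C1OC)C2=O | intermediate (not isolated)
20 | (1R,5S,7S)-5-[(2E)-3,7-dimethylocta-2,6-dienyl]-4-methoxy-8,8-dimethyl-1,7-bis(3-methylbut-2-enyl)bicyclo[3.3.1]non-3-ene-2,9-dione | CC(C)=CCC/C(C)=C/C[C@]12C[C@H](CC=C(C)C)C(C)(C)[C@](CC=C(C)C)(C(=O)C=C1OC)C2=O | intermediate
21 | 3-acetoxybenzoic acid | CC(=O)Oc1cccc(c1)C(=O)O | starting material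
22 | 3-acetoxybenzoyl chloride | CC(=O)Oc1cccc(c1)C(=O)Cl | intermediate
23 | C3 vinyllithium derivative of 20 | CC(C)=CCC/C(C)=C/C[C@]12C[C@H](CC=C(C)C)C(C)(C)[C@](CC=C(C)C)(C(=O)C([Li])=C1OC)C2=O | intermediate (not isolated)
24 | 3-{[(1S,5S,7S)-5-[(2E)-3,7-dimethylocta-2,6-dienyl]-4-methoxy-8,8-dimethyl-1,7-bis(3-methylbut-2-enyl)-2,9-dioxobicyclo[3.3.1]non-3-en-3-yl]carbonyl}phenyl acetate | CC(C)=CCC/C(C)=C/C[C@]12C[C@H](CC=C(C)C)C(C)(C)[C@](CC=C(C)C)(C(=O)C(C(=O)c3cccc(OC(C)=O)c3)=C1OC)C2=O | intermediate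
25 | (1S,5S,7S)-5-[(2E)-3,7-dimethylocta-2,6-dienyl]-4-hydroxy-3-(3-hydroxybenzoyl)-8,8-dimethyl-1,7-bis(3-methylbut-2-enyl)bicyclo[3.3.1]non-3-ene-2,9-dione | CC(C)=CCC/C(C)=C/C[C@]12C[C@H](CC=C(C)C)C(C)(C)[C@](CC=C(C)C)(C(=O)C(C(=O)c3cccc(O)c3)=C1O)C2=O | target

**Totals**
Total step count: 13. Longest linear sequence: 12 (steps 1–10, 12, 13).

**Steps most likely to fail**

Step 5. The trivalent-iodine reagent may oxidise C3 (ylide formation) or hydroxylate/ketalise next to the carbonyl instead of triggering the shift, C1 may migrate in place of C6, or methanol may not be captured. The fallback sets out from 9 and comes back at 11. LiN(iPr)2 (3.3 equiv) gives the alkoxide–dianion of 9, which I2 iodinates at the terminal carbon to the C5-iodo ketol F4. AgOTf then removes iodide while the hydroxyl group pushes C6 across (halohydrin-type semipinacol rearrangement) to give the free trione F5. Trimethylsilyldiazomethane in MeOH/toluene methylates F5 on oxygen to 11, from which the C2 methyl ether F6 is separated.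

Step 3. The cuprate may fail to add to the fully substituted β-carbon lying between the prenyl-bearing carbon and the silyloxy carbon, or electron transfer may expel the γ-silyloxy group. The fallback sets out from 1 and comes back at 12. Cross-metathesis of 1 with 3 gives the free carbinol (4R)-4-hydroxy-3-methyl-2-(3-methylbut-2-enyl)cyclopent-2-en-1-one F1. With excess MeMgBr and catalytic CuBr·SMe2 its magnesium alkoxide holds the reagent and delivers methyl to the β-carbon from its own face (alkoxide-directed conjugate addition, with no bulky silyl ether beside the reacting carbon), and TMSCl then caps both oxygens to give the bis(trimethylsilyl) compound F2. MeLi opens only the enol silyl ether, and annulation with 6 as in step 4 gives the trimethylsilyloxy ketol F3. The methanolic KOH of step 5 strips the trimethylsilyl ether during the ring expansion, so the sequence re-enters the route at carbinol 12.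

Step 9. The dialkylborane may reduce the C2 carbonyl before it reaches the hindered alkene, or the β-branched alkylborane may transmetalate slowly and be lost by protodeboronation. The fallback sets out from 14 and comes back at 17. RhCl(PPh3)3-catalysed hydroboration with pinacolborane, which leaves ketones alone and again delivers hydrogen from the exo face, gives the endo boronate F7. NaBO3 gives the primary alcohol F8, and I2/PPh3/imidazole the iodide F9. Zinc dust with LiCl gives the alkylzinc iodide F10, and Pd(PPh3)4-catalysed Negishi coupling of F10 with 15 gives 17.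

**Further compounds**
F1 | step 3 | (4R)-4-hydroxy-3-methyl-2-(3-methylbut-2-enyl)cyclopent-2-en-1-one | O=C1C[C@@H](O)C(C)=C1CC=C(C)C
F2 | step 3 | trimethyl-[(1R)-2,2-dimethyl-3-(3-methylbut-2-enyl)-4-(trimethylsilyloxy)cyclopent-3-en-1-yl]oxysilane | C[Si](C)(C)OC1=C(CC=C(C)C)C(C)(C)[C@H](O[Si](C)(C)C)C1
F3 | step 3 | (2R,3aS,7aR)-7a-hydroxy-3,3-dimethyl-3a-(3-methylbut-2-enyl)-2-(trimethylsilyloxy)hexahydro-1H-indene-4,6-dione | O[C@]12CC(=O)CC(=O)[C@@]1(CC=C(C)C)C(C)(C)[C@H](O[Si](C)(C)C)C2
F4 | step 5 | ketol 9 carrying iodine on C7 of the indene numbering (C5 of the target) | O[C@]12C(I)C(=O)CC(=O)[C@@]1(CC=C(C)C)C(C)(C)[C@H](O[Si](C)(C)C(C)(C)C)C2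
F5 | step 5 | (1R,5S,7R)-7-(tert-butyldimethylsilyloxy)-8,8-dimethyl-1-(3-methylbut-2-enyl)bicyclo[3.3.1]nonane-2,4,9-trione | [C@H]12C[C@@H](O[Si](C)(C)C(C)(C)C)C(C)(C)[C@](CC=C(C)C)(C(=O)CC1=O)C2=O
F6 | step 5 | C2 methyl enol ether isomer of 11, 7-(tert-butyldimethylsilyloxy)-2-methoxy-8,8-dimethyl-1-(3-methylbut-2-enyl)bicyclo[3.3.1]non-2-ene-4,9-dione | [C@H]12C[C@@H](O[Si](C)(C)C(C)(C)C)C(C)(C)[C@](CC=C(C)C)(C(OC)=CC1=O)C2=O
F7 | step 9 | endo pinacol boronate, 14 hydroborated at the methylidene group (CH2Bpin endo) | [C@H]12C[C@H](CB3OC(C)(C)C(C)(C)O3)C(C)(C)[C@](CC=C(C)C)(C(=O)C=C1OC)C2=O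
F8 | step 9 | 7-endo-hydroxymethyl analogue of 17 | [C@H]12C[C@H](CO)C(C)(C)[C@](CC=C(C)C)(C(=O)C=C1OC)C2=O
F9 | step 9 | 7-endo-iodomethyl analogue of 17 | [C@H]12C[C@H](CI)C(C)(C)[C@](CC=C(C)C)(C(=O)C=C1OC)C2=O
F10 | step 9 | alkylzinc iodide from F9 | [C@H]12C[C@H](C[Zn]I)C(C)(C)[C@](CC=C(C)C)(C(=O)C=C1OC)C2=O
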